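**Assumptions.** The target has no stereocentres, so "single enantiomer" reduces to controlling the two alkene geometries: (Z) in the side chain and (E) in the enone. Compounds 1, 4 and 6 are taken as catalogue items (4 is otherwise one step from 4-hydroxybenzaldehyde and MOMCl). The route is designed from known reaction types and analogies; it has not been run.

## Retrosynthetic overview

1. (Z)-alkene ⇐ aryl alkyne by Lindlar semi-hydrogenation, placed last so the acid-sensitive (Z)-hydroxyalkenyl phenol (prone to chromene formation) never meets acid.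
2. Free phenols ⇐ MOM ethers, cleaved at the alkyne stage.
3. Aryl–alkyne bond ⇐ Sonogashira coupling of the 3'-iodide with 2-methylbut-3-yn-2-ol.
4. (E)-enone ⇐ Claisen–Schmidt condensation of the iodoacetophenone with 4-(methoxymethoxy)benzaldehyde.
5. Iodoacetophenone ⇐ C3-iodination of 2',4'-dihydroxy-6'-methoxyacetophenone. No rings are formed; both benzene rings are purchased.

## Route

**Step 1**
Reactants: 1, 1-(2,4-dihydroxy-6-methoxyphenyl)ethanone
Product: 2, 1-(2,4-dihydroxy-3-iodo-6-methoxyphenyl)ethanone
Conditions: I2 (0.4 equiv), HIO3 (0.2 equiv), EtOH–H2O, rt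
Reagents that add atoms: iodine, II; iodic acid, O[I](=O)=O (oxidant; its iodine is also delivered)
Why: Electrophilic aromatic iodination should favour C3, which is flanked by both free hydroxyls and ortho to the chelated 2-OH (the selectivity I recall for I2/HIO3 on 2,4-dihydroxyacetophenone), and one equivalent of I+ limits di-iodination.

**Step 2**
Reactants: 2, 1-(2,4-dihydroxy-3-iodo-6-methoxyphenyl)ethanone
Product: 3, 1-[3-iodo-6-methoxy-2,4-bis(methoxymethoxy)phenyl]ethanone
Conditions: NaH (2.5 equiv), MOMCl (2.6 equiv), DMF, 0 °C → rt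
Reagents that add atoms: chloromethyl methyl ether (MOMCl), COCCl
Why: Phenoxide O-alkylation (MOM protection) caps both oxygens ortho to iodine, which prevents benzofuran formation in the Sonogashira step and phenoxide deactivation or flavanone closure in the aldol step.

**Step 3**
Reactants: 3, 1-[3-iodo-6-methoxy-2,4-bis(methoxymethoxy)phenyl]ethanone; 4, 4-(methoxymethoxy)benzaldehyde
Product: 5, (E)-1-[3-iodo-6-methoxy-2,4-bis(methoxymethoxy)phenyl]-3-[4-(methoxymethoxy)phenyl]prop-2-en-1-one
Conditions: KOH (aq. 50%, excess), EtOH, rt, 24–48 h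
Reagents that add atoms: 4-(methoxymethoxy)benzaldehyde (4), COCOc1ccc(C=O)cc1
Why: Claisen–Schmidt condensation with E1cB dehydration gives the thermodynamic (E)-enone, and MOM ethers and the aryl iodide are inert to hydroxide.

**Step 4**
Reactants: 5, the iodo-chalcone above; 6, 2-methylbut-3-yn-2-ol
Product: 7, (E)-1-[3-(3-hydroxy-3-methylbut-1-yn-1-yl)-6-methoxy-2,4-bis(methoxymethoxy)phenyl]-3-[4-(methoxymethoxy)phenyl]prop-2-en-1-one
Conditions: PdCl2(PPh3)2 (5 mol %), CuI (10 mol %), Et3N–DMF, 65 °C, Ar; 6 (3 equiv)
Reagents that add atoms: 2-methylbut-3-yn-2-ol (6), CC(C)(O)C#C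
Why: Sonogashira coupling of the aryl iodide with the terminal alkyne proceeds without cycloisomerisation because both flanking oxygens are protected, and the enone and free tertiary alcohol are spectators.

**Step 5**
Reactants: 7, the tris-MOM alkynyl chalcone above
Product: 8, (E)-1-[2,4-dihydroxy-3-(3-hydroxy-3-methylbut-1-yn-1-yl)-6-methoxyphenyl]-3-(4-hydroxyphenyl)prop-2-en-1-one
Conditions: 3 M aq. HCl, MeOH, rt (monitor; quench with NaHCO3)
Reagents that add atoms: none
Why: Acid-catalysed acetal hydrolysis removes all three MOM groups while the side chain is still an alkyne, which cannot close to a chromene and ionises much less readily than the later (Z)-allylic alcohol.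

**Step 6**
Reactants: 8, the alkynyl chalcone triol above
Product: 9, (E)-1-{2,4-dihydroxy-3-[(Z)-3-hydroxy-3-methylbut-1-en-1-yl]-6-methoxyphenyl}-3-(4-hydroxyphenyl)prop-2-en-1-one
Conditions: H2 (1 atm), Lindlar catalyst (Pd/CaCO3/Pb), quinoline, EtOAc, rt; stop at 1 equiv H2; filter through Celite; no acid wash; Et3N-deactivated silica
Reagents that add atoms: none
Why: Lindlar semi-hydrogenation delivers H2 syn on poisoned Pd to set the (Z)-alkene, the alkyne out-competes the enone C=C for the catalyst surface, and the neutral work-up avoids chromene formation.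

## Compound list

1 | 1-(2,4-dihydroxy-6-methoxyphenyl)ethanone | CC(=O)c1c(O)cc(O)cc1OC | starting material
2 | 1-(2,4-dihydroxy-3-iodo-6-methoxyphenyl)ethanone | CC(=O)c1c(O)c(I)c(O)cc1OC | intermediate
3 | 1-[3-iodo-6-methoxy-2,4-bis(methoxymethoxy)phenyl]ethanone | CC(=O)c1c(OCOC)c(I)c(OCOC)cc1OC | intermediate
4 | 4-(methoxymethoxy)benzaldehyde | COCOc1ccc(C=O)cc1 | starting material
5 | (E)-1-[3-iodo-6-methoxy-2,4-bis(methoxymethoxy)phenyl]-3-[4-(methoxymethoxy)phenyl]prop-2-en-1-one | COCOc1ccc(/C=C/C(=O)c2c(OCOC)c(I)c(OCOC)cc2OC)cc1 | intermediate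
6 | 2-methylbut-3-yn-2-ol | CC(C)(O)C#C | starting material
7 | (E)-1-[3-(3-hydroxy-3-methylbut-1-yn-1-yl)-6-methoxy-2,4-bis(methoxymethoxy)phenyl]-3-[4-(methoxymethoxy)phenyl]prop-2-en-1-one | COCOc1ccc(/C=C/C(=O)c2c(OCOC)c(C#CC(C)(C)O)c(OCOC)cc2OC)cc1 | intermediate
8 | (E)-1-[2,4-dihydroxy-3-(3-hydroxy-3-methylbut-1-yn-1-yl)-6-methoxyphenyl]-3-(4-hydroxyphenyl)prop-2-en-1-one | COc1cc(O)c(C#CC(C)(C)O)c(O)c1C(=O)/C=C/c1ccc(O)cc1 | intermediate
9 | (E)-1-{2,4-dihydroxy-3-[(Z)-3-hydroxy-3-methylbut-1-en-1-yl]-6-methoxyphenyl}-3-(4-hydroxyphenyl)prop-2-en-1-one | COc1cc(O)c(/C=C\C(C)(C)O)c(O)c1C(=O)/C=C/c1ccc(O)cc1 | target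

## Summary

Total steps: 6. Longest linear sequence: 6 (1 → 2 → 3 → 5 → 7 → 8 → 9).

Steps most likely to fail, with fallbacks:

1. **Step 6 (Lindlar).** The alkyne is hindered (di-ortho-substituted aryl, tertiary carbinol), so enone C=C reduction or over-reduction may compete. Fallback: drop hydrogenation. Cleave the MOM groups from iodide 5, then attach the side chain with its geometry already set by a stereoretentive Stille coupling with (Z)-4-(tributylstannyl)-2-methylbut-3-en-2-ol (from ethyl (Z)-3-(tributylstannyl)acrylate and MeMgBr). Stille coupling tolerates free phenols.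

2. **Step 5 (acidic MOM removal).** The electron-rich aryl alkyne and propargylic tertiary alcohol may solvolyse or hydrate, and the 2'-hydroxychalcone may close to the flavanone. Fallback: move the acid step ahead of the alkyne. Deprotect iodide 5, peracetylate (Ac2O, pyridine), run the Sonogashira and Lindlar steps on the triacetate, and finish with mild acetate methanolysis (K2CO3, MeOH, 0 °C).

3. **Step 1 (iodination).** C3 versus C5 selectivity is argued by analogy, and di-iodination is possible. Fallback: change the directing logic. First protect only the non-chelated 4-OH (MOMCl, K2CO3, acetone), iodinate ortho to the single remaining chelated phenol (BnNMe3·ICl2, CaCO3, CH2Cl2–MeOH), then protect the 2-OH to reach 3.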